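**Remark.** Locants C1–C13 follow germacranolide numbering: C1 ketone, C4–C5 epoxide, C6 lactone carbinol, C7=C11 butenolide alkene, C8 ester carbinol, C9 hydroxyl carbon, C10 methyl-bearing carbon, C12 lactone carbonyl, C13 acetoxymethyl. PMB = 4-methoxybenzyl, TES = triethylsilyl, IPr = 1,3-bis(2,6-diisopropylphenyl)imidazol-2-ylidene. Compound 2, the ProPhenol ligand, free IPr and Novozym 435 are taken as catalogue items.

**Plan**
- Retrosynthesis: the O8 and O13 acyl groups come off first; then the lactone and the ten-membered ring are cut together at C6–C7, C11–C12 and C12–O, giving an alkyne (C7≡C11), an aldehyde (C6=O) and CO. The chain is then cut at C3–C4 (conjugate alkenylation), C9–C10 (aldol) and C7–C8 (alkynylation).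
- Enabling feature: the five butenolide ring atoms C7=C11–C12(=O)–O–C6 are an alkyne, an aldehyde and carbon monoxide, and C7 and C11 both carry oxygenated carbons (C8, C13), so the alkyne is a but-2-yne-1,4-diol unit that one propargyl ether supplies.
- Forward: the open chain C13–C11≡C7–C8–C9–C10–C1–C2–C3–C4=C5–C6 is built linearly, the epoxide and then the aldehyde are made, one nickel-mediated (2+2+1) step closes the ten-membered carbocycle and the lactone together, and deprotection and two acylations finish the route.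
- Stereochemistry: C8 comes from catalytic asymmetric alkynylation (made as the epimer and inverted at the end by Mitsunobu esterification); C9/C10 from an anti-selective boron aldol under Felkin control by C8; C4/C5 from Sharpless epoxidation; C6 from the key step under control of the epoxide and the forming ring.

Key step: step 10

**Route**

Step 1
Reactants: 1 (E)-but-2-enal; 2 4-methoxybenzyl propargyl ether
Product: 3 (4R,5E)-1-[(4-methoxybenzyl)oxy]hept-5-en-2-yn-4-ol
Conditions: Me2Zn, ProPhenol ligand (antipode giving 4R), Ph3P=O, toluene, 0 °C; aq. NH4Cl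
Reagents that add atoms: none
Why: Zinc–ProPhenol-catalysed asymmetric alkynylation of an enal, in which the chiral dinuclear zinc catalyst delivers the alkynyl group to one aldehyde face in a 1,2-addition and so sets C8 (4R in 3, the epimer of the target on purpose).

Step 2
Reactants: 3 (4R,5E)-1-[(4-methoxybenzyl)oxy]hept-5-en-2-yn-4-ol
Product: 4 (4R,5E)-1,4-bis[(4-methoxybenzyl)oxy]hept-5-en-2-yne
Conditions: NaH, PMBCl, Bu4NI (cat.), THF/DMF, 0 °C to rt
Reagents that add atoms: 4-methoxybenzyl chloride, COc1ccc(CCl)cc1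
Why: Williamson etherification of the alkoxide with a benzylic chloride, which touches no stereocentre.

Step 3
Reactants: 4 (4R,5E)-1,4-bis[(4-methoxybenzyl)oxy]hept-5-en-2-yne
Product: 6 (2S)-2,5-bis[(4-methoxybenzyl)oxy]pent-3-ynal, via ozonide 5 (not isolated)
Conditions: O3 (1 equiv), CH2Cl2, −78 °C; then PPh3, −78 °C to rt; used crude
Reagents that add atoms: ozone, [O-][O+]=O
Why: Ozonolysis with reductive work-up, in which the disubstituted alkene should react far faster than the alkyne or the anisyl rings; the neighbouring stereocentre is not involved, and the aldehyde is used at once to avoid epimerisation.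

Step 4
Reactants: 6 (2S)-2,5-bis[(4-methoxybenzyl)oxy]pent-3-ynal; 7 pent-1-en-3-one
Product: 9 (4S,5R,6S)-5-hydroxy-6,9-bis[(4-methoxybenzyl)oxy]-4-methylnon-1-en-7-yn-3-one, via boron enolate 8 (not isolated)
Conditions: 7, Cy2BCl, Et3N, Et2O, −78 °C; then 6, −78 to −20 °C; MeOH/pH 7 buffer
Reagents that add atoms: none
Why: Anti-selective boron aldol reaction, in which Cy2BCl/Et3N gives the (E)-enolate 8 from the only enolisable side of 7, the chair transition state gives the 9,10-anti pair, and Felkin–Anh/Cornforth control by the C8 ether oxygen gives the 8,9-anti relation, hence 9R,10S.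

Step 5
Reactants: 9 (4S,5R,6S)-5-hydroxy-6,9-bis[(4-methoxybenzyl)oxy]-4-methylnon-1-en-7-yn-3-one
Product: 10 (4S,5R,6S)-6,9-bis[(4-methoxybenzyl)oxy]-4-methyl-5-[(triethylsilyl)oxy]non-1-en-7-yn-3-one
Conditions: TESOTf, 2,6-lutidine, CH2Cl2, −78 °C
Reagents that add atoms: triethylsilyl trifluoromethanesulfonate, CC[Si](CC)(CC)OS(=O)(=O)C(F)(F)F
Why: Silylation of the secondary alcohol at low temperature, done without delay so that the β-hydroxy vinyl ketone cannot undergo retro-aldol or oxa-Michael closure.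

Step 6
Reactants: 11 but-2-yn-1-ol
Product: 12 (2Z)-3-(4,4,5,5-tetramethyl-1,3,2-dioxaborolan-2-yl)but-2-en-1-ol (boron trans to CH2OH)
Conditions: B2pin2, (SIMes)CuCl (5 mol%), NaOtBu (cat.), MeOH, THF, rt
Reagents that add atoms: bis(pinacolato)diboron, CC1(C)OB(OC1(C)C)B1OC(C)(C)C(C)(C)O1
Why: Copper-catalysed formal hydroboration of a propargylic alcohol, in which syn addition of Cu–Bpin with boron at the carbon remote from oxygen and protonation with retention should place boron trans to the CH2OH group.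

Step 7
Reactants: 10 (4S,5R,6S)-6,9-bis[(4-methoxybenzyl)oxy]-4-methyl-5-[(triethylsilyl)oxy]non-1-en-7-yn-3-one; 12 (2Z)-3-(4,4,5,5-tetramethyl-1,3,2-dioxaborolan-2-yl)but-2-en-1-ol
Product: 13 (2E,7S,8R,9S)-1-hydroxy-9,12-bis[(4-methoxybenzyl)oxy]-3,7-dimethyl-8-[(triethylsilyl)oxy]dodec-2-en-10-yn-6-one
Conditions: [Rh(cod)OH]2 (2.5 mol%), dioxane/H2O (10:1), 40 °C
Reagents that add atoms: none
Why: Rhodium-catalysed conjugate addition of an alkenylboronate to a vinyl ketone (Hayashi–Miyaura reaction), in which the alkenyl group transfers with retention of geometry to make the C3–C4 bond and the E-trisubstituted allylic alcohol; no stereocentre is formed.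

Step 8
Reactants: 13 (2E,7S,8R,9S)-1-hydroxy-9,12-bis[(4-methoxybenzyl)oxy]-3,7-dimethyl-8-[(triethylsilyl)oxy]dodec-2-en-10-yn-6-one
Product: 14 (4S,5R,6S)-1-[(2R,3R)-3-(hydroxymethyl)-2-methyloxiran-2-yl]-6,9-bis[(4-methoxybenzyl)oxy]-4-methyl-5-[(triethylsilyl)oxy]non-7-yn-3-one
Conditions: Ti(OiPr)4 (10 mol%), D-(−)-diethyl tartrate (12 mol%), t-BuOOH, 4 Å MS, CH2Cl2, −20 °C
Reagents that add atoms: tert-butyl hydroperoxide, CC(C)(C)OO
Why: Sharpless asymmetric epoxidation of an E-trisubstituted allylic alcohol, in which the D-(−)-tartrate catalyst delivers oxygen to the face that gives the (4R,5R)-epoxide under reagent control, as for geraniol.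

Step 9
Reactants: 14 (4S,5R,6S)-1-[(2R,3R)-3-(hydroxymethyl)-2-methyloxiran-2-yl]-6,9-bis[(4-methoxybenzyl)oxy]-4-methyl-5-[(triethylsilyl)oxy]non-7-yn-3-one
Product: 15 (2S,3R)-3-{(4S,5R,6S)-6,9-bis[(4-methoxybenzyl)oxy]-4-methyl-3-oxo-5-[(triethylsilyl)oxy]non-7-yn-1-yl}-3-methyloxirane-2-carbaldehyde
Conditions: TEMPO (10 mol%), PhI(OAc)2, CH2Cl2, rt; used at once
Reagents that add atoms: none
Why: TEMPO/PhI(OAc)2 oxidation of a primary alcohol to the aldehyde under near-neutral conditions that should leave the epoxide, the silyl ether and the PMB ethers intact.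

Step 10
Reactants: 15 (2S,3R)-3-{(4S,5R,6S)-6,9-bis[(4-methoxybenzyl)oxy]-4-methyl-3-oxo-5-[(triethylsilyl)oxy]non-7-yn-1-yl}-3-methyloxirane-2-carbaldehyde
Product: 17 (4R,5R,6S,8S,9R,10S)-4,5-epoxy-8,13-bis[(4-methoxybenzyl)oxy]-1-oxo-9-[(triethylsilyl)oxy]germacr-7(11)-en-12,6-olide, via oxanickelacyclopentene 16 (not isolated)
Conditions: Ni(cod)2 (1.2 equiv), IPr (1.2 equiv), toluene, 15 added by syringe pump (final 0.002 M), 23 °C; then CO (1 atm), 23 °C
Reagents that add atoms: carbon monoxide, [C-]#[O+]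
Why: Proposed new method: zerovalent nickel binds the alkyne C7≡C11 and the aldehyde C6=O of 15 and couples them by oxidative cyclization to the oxanickelacyclopentene 16 (C6–C7 made), CO then inserts into the Ni–C11 bond and C(acyl)–O reductive elimination releases the butenolide, so the sequence is a hetero-Pauson–Khand-type (2+2+1) cycloaddition in which CO becomes C12. The closest known reaction types are the zerovalent nickel/N-heterocyclic carbene oxidative cyclization of ynals that underlies their reductive macrocyclization, the carbonylation of isolated oxanickelacyclopentenes to butenolides, and molybdenum- or ruthenium-mediated hetero-Pauson–Khand closures of five- and six-membered rings; here these are joined and applied to a ten-membered ring. The ten-membered carbocycle closes in the exo mode (bond to the alkyne carbon that carries the tether, C7=C11 left exocyclic to that ring), and the five-membered lactone closes by the (2+2+1) union of C7=C11, C6–O and CO. The new stereocentre C6 is expected to be set by the epoxide carbon C5: C7 attacks anti to the C5–O bond while the nickel-bound carbonyl oxygen stays on the outside of the forming ring, anti to C4, which gives 6S. The step needs regioselectivity (C6 to C7, not C11), which the bulky carbene should secure by keeping nickel next to the small CH2OPMB end; chemoselectivity for the aldehyde over the C1 ketone, which the much higher reactivity of aldehydes in oxidative cyclization should secure; and ring closure over oligomerization, for which high dilution and the stoichiometric metal are used.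

Step 11
Reactants: 17 (4R,5R,6S,8S,9R,10S)-4,5-epoxy-8,13-bis[(4-methoxybenzyl)oxy]-1-oxo-9-[(triethylsilyl)oxy]germacr-7(11)-en-12,6-olide
Product: 18 (4R,5R,6S,8S,9R,10S)-4,5-epoxy-8,13-dihydroxy-1-oxo-9-[(triethylsilyl)oxy]germacr-7(11)-en-12,6-olide
Conditions: DDQ (2.5 equiv), CH2Cl2/pH 7 buffer, 0 °C
Reagents that add atoms: none
Why: Oxidative cleavage of both PMB ethers by DDQ (hydride abstraction, then hydrolysis of the oxocarbenium ion) in buffered medium, to which the silyl ether, epoxide and lactone should be inert.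

Step 12
Reactants: 18 (4R,5R,6S,8S,9R,10S)-4,5-epoxy-8,13-dihydroxy-1-oxo-9-[(triethylsilyl)oxy]germacr-7(11)-en-12,6-olide
Product: 19 (4R,5R,6S,8S,9R,10S)-13-acetoxy-4,5-epoxy-8-hydroxy-1-oxo-9-[(triethylsilyl)oxy]germacr-7(11)-en-12,6-olide
Conditions: Novozym 435 (immobilised Candida antarctica lipase B), vinyl acetate, t-BuOMe, 30 °C
Reagents that add atoms: vinyl acetate, CC(=O)OC=C
Why: Lipase-catalysed transesterification with an irreversible acyl donor, in which the enzyme should acylate the unhindered primary C13 hydroxyl and leave the hindered secondary C8 hydroxyl untouched.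

Step 13
Reactants: 19 (4R,5R,6S,8S,9R,10S)-13-acetoxy-4,5-epoxy-8-hydroxy-1-oxo-9-[(triethylsilyl)oxy]germacr-7(11)-en-12,6-olide
Product: 20 (4R,5R,6S,8R,9R,10S)-13-acetoxy-4,5-epoxy-8-(methacryloyloxy)-1-oxo-9-[(triethylsilyl)oxy]germacr-7(11)-en-12,6-olide
Conditions: methacrylic acid, PPh3, DIAD, toluene, 0 °C to rt
Reagents that add atoms: methacrylic acid, C=C(C)C(=O)O
Why: Mitsunobu esterification, in which methacrylate displaces the alkoxyphosphonium group at C8 in an SN2 reaction, so the ester is installed and C8 is inverted from S to R in one operation.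

Step 14
Reactants: 20 (4R,5R,6S,8R,9R,10S)-13-acetoxy-4,5-epoxy-8-(methacryloyloxy)-1-oxo-9-[(triethylsilyl)oxy]germacr-7(11)-en-12,6-olide
Product: 21 (4R,5R,6S,8R,9R,10S)-13-acetoxy-4,5-epoxy-9-hydroxy-8-(methacryloyloxy)-1-oxogermacr-7(11)-en-12,6-olide (CNP0185951.1)
Conditions: HF·pyridine, pyridine, THF, 0 °C
Reagents that add atoms: none
Why: Fluoride-mediated cleavage of the triethylsilyl ether under buffered conditions that should spare both esters, the epoxide and the base-sensitive butenolide.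

**Compound list**

1 | (E)-but-2-enal | C/C=C/C=O | starting material
2 | 4-methoxybenzyl propargyl ether | C#CCOCc1ccc(OC)cc1 | starting material
3 | (4R,5E)-1-[(4-methoxybenzyl)oxy]hept-5-en-2-yn-4-ol | COc1ccc(COCC#C[C@H](O)/C=C/C)cc1 | intermediate
4 | (4R,5E)-1,4-bis[(4-methoxybenzyl)oxy]hept-5-en-2-yne | COc1ccc(COCC#C[C@H](OCc2ccc(OC)cc2)/C=C/C)cc1 | intermediate
5 | 3-{(1S)-1,4-bis[(4-methoxybenzyl)oxy]but-2-yn-1-yl}-5-methyl-1,2,4-trioxolane (ozonide, ring carbons as a mixture) | COc1ccc(COCC#C[C@H](OCc2ccc(OC)cc2)C2OOC(C)O2)cc1 | intermediate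
6 | (2S)-2,5-bis[(4-methoxybenzyl)oxy]pent-3-ynal | COc1ccc(COCC#C[C@H](OCc2ccc(OC)cc2)C=O)cc1 | intermediate
7 | pent-1-en-3-one | CCC(=O)C=C | starting material
8 | dicyclohexyl[(3E)-penta-1,3-dien-3-yloxy]borane (methyl trans to O–B) | C/C=C(/OB(C1CCCCC1)C1CCCCC1)C=C | intermediate
9 | (4S,5R,6S)-5-hydroxy-6,9-bis[(4-methoxybenzyl)oxy]-4-methylnon-1-en-7-yn-3-one | COc1ccc(COCC#C[C@H](OCc2ccc(OC)cc2)[C@H](O)[C@H](C)C(=O)C=C)cc1 | intermediate
10 | (4S,5R,6S)-6,9-bis[(4-methoxybenzyl)oxy]-4-methyl-5-[(triethylsilyl)oxy]non-1-en-7-yn-3-one | COc1ccc(COCC#C[C@H](OCc2ccc(OC)cc2)[C@H](O[Si](CC)(CC)CC)[C@H](C)C(=O)C=C)cc1 | intermediate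
11 | but-2-yn-1-ol | CC#CCO | starting material
12 | (2Z)-3-(4,4,5,5-tetramethyl-1,3,2-dioxaborolan-2-yl)but-2-en-1-ol | C/C(=C\CO)B1OC(C)(C)C(C)(C)O1 | intermediate
13 | (2E,7S,8R,9S)-1-hydroxy-9,12-bis[(4-methoxybenzyl)oxy]-3,7-dimethyl-8-[(triethylsilyl)oxy]dodec-2-en-10-yn-6-one | COc1ccc(COCC#C[C@H](OCc2ccc(OC)cc2)[C@H](O[Si](CC)(CC)CC)[C@H](C)C(=O)CC/C(C)=C/CO)cc1 | intermediate
14 | (4S,5R,6S)-1-[(2R,3R)-3-(hydroxymethyl)-2-methyloxiran-2-yl]-6,9-bis[(4-methoxybenzyl)oxy]-4-methyl-5-[(triethylsilyl)oxy]non-7-yn-3-one | COc1ccc(COCC#C[C@H](OCc2ccc(OC)cc2)[C@H](O[Si](CC)(CC)CC)[C@H](C)C(=O)CC[C@@]2(C)O[C@@H]2CO)cc1 | intermediate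
15 | (2S,3R)-3-{(4S,5R,6S)-6,9-bis[(4-methoxybenzyl)oxy]-4-methyl-3-oxo-5-[(triethylsilyl)oxy]non-7-yn-1-yl}-3-methyloxirane-2-carbaldehyde | COc1ccc(COCC#C[C@H](OCc2ccc(OC)cc2)[C@H](O[Si](CC)(CC)CC)[C@H](C)C(=O)CC[C@@]2(C)O[C@@H]2C=O)cc1 | intermediate
16 | (IPr)-ligated oxanickelacyclopentene, ring Ni–O6–C6–C7=C11, fused to the ten-membered ring (4R,5R,6S,8S,9R,10S) | COc1ccc(CO[C@H]2C3=C(COCc4ccc(OC)cc4)[Ni](=C4N(c5c(C(C)C)cccc5C(C)C)C=CN4c4c(C(C)C)cccc4C(C)C)O[C@@H]3[C@H]3O[C@]3(C)CCC(=O)[C@@H](C)[C@H]2O[Si](CC)(CC)CC)cc1 | intermediate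
17 | (4R,5R,6S,8S,9R,10S)-4,5-epoxy-8,13-bis[(4-methoxybenzyl)oxy]-1-oxo-9-[(triethylsilyl)oxy]germacr-7(11)-en-12,6-olide | COc1ccc(CO[C@H]2C3=C(COCc4ccc(OC)cc4)C(=O)O[C@@H]3[C@H]3O[C@]3(C)CCC(=O)[C@@H](C)[C@H]2O[Si](CC)(CC)CC)cc1 | intermediate
18 | (4R,5R,6S,8S,9R,10S)-4,5-epoxy-8,13-dihydroxy-1-oxo-9-[(triethylsilyl)oxy]germacr-7(11)-en-12,6-olide | O[C@H]1C2=C(CO)C(=O)O[C@@H]2[C@H]2O[C@]2(C)CCC(=O)[C@@H](C)[C@H]1O[Si](CC)(CC)CC | intermediate
19 | (4R,5R,6S,8S,9R,10S)-13-acetoxy-4,5-epoxy-8-hydroxy-1-oxo-9-[(triethylsilyl)oxy]germacr-7(11)-en-12,6-olide | O[C@H]1C2=C(COC(C)=O)C(=O)O[C@@H]2[C@H]2O[C@]2(C)CCC(=O)[C@@H](C)[C@H]1O[Si](CC)(CC)CC | intermediate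
20 | (4R,5R,6S,8R,9R,10S)-13-acetoxy-4,5-epoxy-8-(methacryloyloxy)-1-oxo-9-[(triethylsilyl)oxy]germacr-7(11)-en-12,6-olide | C=C(C)C(=O)O[C@@H]1C2=C(COC(C)=O)C(=O)O[C@@H]2[C@H]2O[C@]2(C)CCC(=O)[C@@H](C)[C@H]1O[Si](CC)(CC)CC | intermediate
21 | (4R,5R,6S,8R,9R,10S)-13-acetoxy-4,5-epoxy-9-hydroxy-8-(methacryloyloxy)-1-oxogermacr-7(11)-en-12,6-olide (CNP0185951.1) | C=C(C)C(=O)O[C@@H]1C2=C(COC(C)=O)C(=O)O[C@@H]2[C@H]2O[C@]2(C)CCC(=O)[C@@H](C)[C@H]1O | target

**Step count**

Total: 14 steps. Longest linear sequence: 13 steps (steps 1–5 and 7–14).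

**Steps most likely to fail, with fallbacks**

1. Step 10 (proposed new method). What may go wrong: intermolecular alkyne–aldehyde coupling may outrun ring closure, the nickelacycle may lose the β-alkoxy group or fail to insert CO, the epoxy aldehyde may be opened by the metal, or the aldehyde face may be chosen poorly. The fallback uses known chemistry, a Nozaki–Hiyama–Kishi macrocyclisation with in situ lactonisation; it sets out from 4 and returns at 17.
   - Titanium-mediated carboxylation–iodination of the alkyne of 4 (Ti(OiPr)4, i-PrMgCl, Et2O, −78 to −50 °C; CO2; then I2) should give the (Z)-β-iodo acid F1. CO2 should enter at the less hindered alkyne carbon C11, and iodine replaces titanium at C7 on the same side.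
   - Me3SiCHN2 gives the methyl ester F2, and ozonolysis as in step 3 gives the iodoenoate aldehyde F3.
   - The boron aldol with 7 as in step 4 gives the β-hydroxy enone F4, and silylation as in step 5 gives the triethylsilyl ether F5.
   - Conjugate alkenylation with 12 as in step 7 gives the allylic alcohol F6, Sharpless epoxidation as in step 8 the epoxy alcohol F7, and oxidation as in step 9 the epoxy aldehyde F8.
   - CrCl2 (excess) with NiCl2 (catalytic) in DMSO/THF at high dilution then adds the alkenylchromium species at C7 to the aldehyde C6, and the chromium alkoxide closes the lactone on the neighbouring methyl ester to give 17.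

2. Step 13. What may go wrong: at the hindered ring carbinol, elimination or ionisation with loss of configuration may compete with clean SN2 inversion. The fallback replaces the displacement by an oxidation–reduction inversion followed by acylation; it sets out from 19 and returns at 20. Dess–Martin periodinane oxidises 19 to the C8 ketone F9. Luche reduction (CeCl3·7H2O, NaBH4, MeOH, −78 °C) should attack the conjugated C8 ketone in preference to the saturated C1 ketone and from the outer face of the ring, giving the 8R alcohol F10. Methacrylic anhydride with DMAP and Et3N then gives 20.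

3. Step 4. What may go wrong: the vinyl ketone may polymerise or add to its own enolate during enolisation, and the α-alkoxy aldehyde may epimerise. The fallback makes the enone after the aldol; it sets out from 6 and returns at 10. The same boron aldol with pentan-3-one (Cy2BCl, Et3N) gives the ethyl ketone aldol F11, and TESOTf/2,6-lutidine gives the silyl ether F12. Kinetic enolisation on the ethyl side (LDA, Me3SiCl, THF, −78 °C) gives the trimethylsilyl enol ether F13, and Saegusa–Ito oxidation (Pd(OAc)2, MeCN) gives 10.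

**Further compounds**

F1 | step 10 | (2Z,4R,5E)-3-iodo-4-[(4-methoxybenzyl)oxy]-2-{[(4-methoxybenzyl)oxy]methyl}hepta-2,5-dienoic acid | C/C=C/[C@@H](OCc1ccc(OC)cc1)/C(I)=C(/C(=O)O)COCc1ccc(OC)cc1
F2 | step 10 | methyl (2Z,4R,5E)-3-iodo-4-[(4-methoxybenzyl)oxy]-2-{[(4-methoxybenzyl)oxy]methyl}hepta-2,5-dienoate | C/C=C/[C@@H](OCc1ccc(OC)cc1)/C(I)=C(/C(=O)OC)COCc1ccc(OC)cc1
F3 | step 10 | methyl (2Z,4R)-3-iodo-4-[(4-methoxybenzyl)oxy]-2-{[(4-methoxybenzyl)oxy]methyl}-5-oxopent-2-enoate | O=C[C@@H](OCc1ccc(OC)cc1)/C(I)=C(/C(=O)OC)COCc1ccc(OC)cc1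
F4 | step 10 | methyl (2Z,4R,5R,6S)-5-hydroxy-3-iodo-4-[(4-methoxybenzyl)oxy]-2-{[(4-methoxybenzyl)oxy]methyl}-6-methyl-7-oxonona-2,8-dienoate | C=CC(=O)[C@@H](C)[C@@H](O)[C@@H](OCc1ccc(OC)cc1)/C(I)=C(/C(=O)OC)COCc1ccc(OC)cc1
F5 | step 10 | methyl (2Z,4R,5R,6S)-3-iodo-4-[(4-methoxybenzyl)oxy]-2-{[(4-methoxybenzyl)oxy]methyl}-6-methyl-7-oxo-5-[(triethylsilyl)oxy]nona-2,8-dienoate | C=CC(=O)[C@@H](C)[C@@H](O[Si](CC)(CC)CC)[C@@H](OCc1ccc(OC)cc1)/C(I)=C(/C(=O)OC)COCc1ccc(OC)cc1
F6 | step 10 | methyl (2Z,4R,5R,6S,10E)-12-hydroxy-3-iodo-4-[(4-methoxybenzyl)oxy]-2-{[(4-methoxybenzyl)oxy]methyl}-6,10-dimethyl-7-oxo-5-[(triethylsilyl)oxy]dodeca-2,10-dienoate | OC/C=C(C)/CCC(=O)[C@@H](C)[C@@H](O[Si](CC)(CC)CC)[C@@H](OCc1ccc(OC)cc1)/C(I)=C(/C(=O)OC)COCc1ccc(OC)cc1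
F7 | step 10 | methyl (2Z,4R,5R,6S)-9-[(2R,3R)-3-(hydroxymethyl)-2-methyloxiran-2-yl]-3-iodo-4-[(4-methoxybenzyl)oxy]-2-{[(4-methoxybenzyl)oxy]methyl}-6-methyl-7-oxo-5-[(triethylsilyl)oxy]non-2-enoate | OC[C@H]1O[C@]1(C)CCC(=O)[C@@H](C)[C@@H](O[Si](CC)(CC)CC)[C@@H](OCc1ccc(OC)cc1)/C(I)=C(/C(=O)OC)COCc1ccc(OC)cc1
F8 | step 10 | methyl (2Z,4R,5R,6S)-9-[(2R,3S)-3-formyl-2-methyloxiran-2-yl]-3-iodo-4-[(4-methoxybenzyl)oxy]-2-{[(4-methoxybenzyl)oxy]methyl}-6-methyl-7-oxo-5-[(triethylsilyl)oxy]non-2-enoate | O=C[C@H]1O[C@]1(C)CCC(=O)[C@@H](C)[C@@H](O[Si](CC)(CC)CC)[C@@H](OCc1ccc(OC)cc1)/C(I)=C(/C(=O)OC)COCc1ccc(OC)cc1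
F9 | step 13 | (4R,5R,6S,9R,10S)-13-acetoxy-4,5-epoxy-1,8-dioxo-9-[(triethylsilyl)oxy]germacr-7(11)-en-12,6-olide | O=C1C2=C(COC(C)=O)C(=O)O[C@@H]2[C@H]2O[C@]2(C)CCC(=O)[C@@H](C)[C@H]1O[Si](CC)(CC)CC
F10 | step 13 | (4R,5R,6S,8R,9R,10S)-13-acetoxy-4,5-epoxy-8-hydroxy-1-oxo-9-[(triethylsilyl)oxy]germacr-7(11)-en-12,6-olide | O[C@@H]1C2=C(COC(C)=O)C(=O)O[C@@H]2[C@H]2O[C@]2(C)CCC(=O)[C@@H](C)[C@H]1O[Si](CC)(CC)CC
F11 | step 4 | (4S,5R,6S)-5-hydroxy-6,9-bis[(4-methoxybenzyl)oxy]-4-methylnon-7-yn-3-one | COc1ccc(COCC#C[C@H](OCc2ccc(OC)cc2)[C@H](O)[C@H](C)C(=O)CC)cc1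
F12 | step 4 | (4S,5R,6S)-6,9-bis[(4-methoxybenzyl)oxy]-4-methyl-5-[(triethylsilyl)oxy]non-7-yn-3-one | COc1ccc(COCC#C[C@H](OCc2ccc(OC)cc2)[C@H](O[Si](CC)(CC)CC)[C@H](C)C(=O)CC)cc1
F13 | step 4 | (2Z,4S,5R,6S)-6,9-bis[(4-methoxybenzyl)oxy]-4-methyl-5-[(triethylsilyl)oxy]-3-[(trimethylsilyl)oxy]non-2-en-7-yne | COc1ccc(COCC#C[C@H](OCc2ccc(OC)cc2)[C@H](O[Si](CC)(CC)CC)[C@H](C)/C(O[Si](C)(C)C)=C/C)cc1
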